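**Retrosynthetic overview**

- The phenol OH is introduced last, by sterically controlled Ir-catalysed C–H borylation/oxidation of 1-heptadecyl-2,3-dimethoxybenzene at the only ring C–H that has no ortho neighbour.
- The C17 chain is cut at the CH2–CH2 bond between chain carbons C8 and C9 (counted from the ring). This leads to two acids, each one carbon longer: 9-(2,3-dimethoxyphenyl)nonanoic acid and decanoic acid. They are joined as their N-hydroxyphthalimide esters by a Ni-electrocatalytic doubly decarboxylative coupling; both CO2 units and both phthalimide groups leave in that step.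
- Enabling feature: C8 and C9 are two unactivated primary sp3 carbons inside an unbranched, unfunctionalised polymethylene chain, so each can be the carboxyl-bearing carbon of a fatty acid and become a primary radical. The electron-rich dimethoxybenzene ring sits eight CH2 groups away and is inert at a cathode, which is why the coupling is run reductively and not as an anodic Kolbe electrolysis.
- The aryl acid comes from 2,3-dimethoxybenzaldehyde by Wittig olefination with a carboxyheptyl ylide, then hydrogenation.
- No ring is formed; the benzene ring is bought intact and no protecting group is used.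

Key step: step 5

Remark on the chemistry: the target has no stereocentre and no stereogenic double bond, so it is one achiral compound and no stereocontrol is needed. In 9 the chain carbon is ring C1 and the methoxy groups are on C2 and C3.

**Route**

Step 1
Reactants: 1 2,3-dimethoxybenzaldehyde; 2 (7-carboxyheptyl)triphenylphosphonium bromide
Product: 4 (Z)-9-(2,3-dimethoxyphenyl)non-8-enoic acid, via ylide carboxylate 3 (not isolated)
Conditions: 2 (1.2 equiv), NaHMDS (2.4 equiv), THF, 0 °C; then 1, 0 °C to rt; aq. HCl work-up
Reagents that add atoms: none
Why: Wittig olefination, in which the non-stabilised ylide formed from 2 with two equivalents of base (carboxylate first, then ylide) should add to the aryl aldehyde to give mainly the Z-alkene, whose geometry does not matter because step 2 removes it.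

Step 2
Reactants: 4 (Z)-9-(2,3-dimethoxyphenyl)non-8-enoic acid
Product: 5 9-(2,3-dimethoxyphenyl)nonanoic acid
Conditions: H2 (1 atm), 10% Pd/C, EtOAc, rt
Reagents that add atoms: none
Why: Heterogeneous catalytic hydrogenation of a 1,2-disubstituted styrenic alkene, under which the aryl methyl ethers and the carboxylic acid should be inert.

Step 3
Reactants: 5 9-(2,3-dimethoxyphenyl)nonanoic acid
Product: 6 1,3-dioxoisoindolin-2-yl 9-(2,3-dimethoxyphenyl)nonanoate
Conditions: N-hydroxyphthalimide, DIC, DMAP (cat.), CH2Cl2, rt
Reagents that add atoms: N-hydroxyphthalimide, O=C1c2ccccc2C(=O)N1O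
Why: Carbodiimide-mediated (Steglich-type) esterification of a primary acid with N-hydroxyphthalimide should give the redox-active ester, with no other nucleophilic group in the molecule to compete.

Step 4
Reactants: 7 decanoic acid
Product: 8 1,3-dioxoisoindolin-2-yl decanoate
Conditions: N-hydroxyphthalimide, DIC, DMAP (cat.), CH2Cl2, rt
Reagents that add atoms: N-hydroxyphthalimide, O=C1c2ccccc2C(=O)N1O
Why: The same carbodiimide-mediated esterification turns the cheap C10 acid into the redox-active ester that is used in excess in step 5.

Step 5
Reactants: 6 1,3-dioxoisoindolin-2-yl 9-(2,3-dimethoxyphenyl)nonanoate; 8 1,3-dioxoisoindolin-2-yl decanoate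
Product: 9 1-heptadecyl-2,3-dimethoxybenzene
Conditions: 6 (1 equiv), 8 (3 equiv), NiCl2·6H2O (cat.), 2,2':6',2''-terpyridine (cat.), AgNO3 (substoich.), NMP, Mg(+)/RVC(−), undivided cell, constant current, rt
Reagents that add atoms: none
Why: Cathodically generated low-valent nickel–terpyridine should transfer one electron to each N-acyloxyphthalimide, whose N–O bond breaks with loss of CO2 to give the primary 8-aryloctyl and nonyl radicals; these are captured at nickel, and reductive elimination from the dialkylnickel species should form the C8–C9 bond of the chain. The closest known reaction type is the Ni-electrocatalytic doubly decarboxylative C(sp3)–C(sp3) coupling of two redox-active esters, a reductive counterpart of mixed Kolbe electrolysis that is established for primary/primary pairs. No ring is closed and no stereocentre is formed. The selectivity required is cross-coupling over homocoupling, which is statistical and is biased by the threefold excess of 8; the by-product hydrocarbon from 8 has no polar group and the dimer of the aryl half has four methoxy groups, so both should separate from 9 on silica. The substrate suits the step because the dimethoxybenzene ring is not reduced at the working potential and never meets an oxidising anode (the magnesium anode is sacrificial). The eight-methylene spacer keeps the radical primary and non-benzylic and leaves it no feasible cyclisation onto the ring.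

Step 6
Reactants: 9 1-heptadecyl-2,3-dimethoxybenzene
Product: 11 3-heptadecyl-4,5-dimethoxyphenol, via aryl pinacol boronate 10 (not isolated)
Conditions: [Ir(OMe)(cod)]2 (cat.), dtbpy (cat.), B2pin2 (1.0 equiv), THF, 80 °C; then aq. H2O2, NaOH, 0 °C
Reagents that add atoms: bis(pinacolato)diboron, CC1(C)OB(OC1(C)C)B1OC(C)(C)C(C)(C)O1 (boryl group of intermediate 10 only); hydrogen peroxide, OO (the phenol oxygen)
Why: Sterically controlled Ir-catalysed aromatic C–H borylation followed by oxidation of the C–B bond in the same flask should put the oxygen at ring C5 of 9, the only C–H with no ortho substituent (C4 is next to a methoxy group and C6 next to the chain), which is the phenol position of the target.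

**Compound list**

1 | 2,3-dimethoxybenzaldehyde | COc1cccc(C=O)c1OC | starting material
2 | (7-carboxyheptyl)triphenylphosphonium bromide | [Br-].OC(=O)CCCCCCC[P+](c1ccccc1)(c1ccccc1)c1ccccc1 | starting material
3 | sodium 8-(triphenylphosphoranylidene)octanoate (ylide carboxylate) | [Na+].[O-]C(=O)CCCCCCC=P(c1ccccc1)(c1ccccc1)c1ccccc1 | intermediate (not isolated)
4 | (Z)-9-(2,3-dimethoxyphenyl)non-8-enoic acid | COc1cccc(/C=C\CCCCCCC(=O)O)c1OC | intermediate
5 | 9-(2,3-dimethoxyphenyl)nonanoic acid | COc1cccc(CCCCCCCCC(=O)O)c1OC | intermediate
6 | 1,3-dioxoisoindolin-2-yl 9-(2,3-dimethoxyphenyl)nonanoate | COc1cccc(CCCCCCCCC(=O)ON2C(=O)c3ccccc3C2=O)c1OC | intermediate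
7 | decanoic acid | CCCCCCCCCC(=O)O | starting material
8 | 1,3-dioxoisoindolin-2-yl decanoate | CCCCCCCCCC(=O)ON1C(=O)c2ccccc2C1=O | intermediate
9 | 1-heptadecyl-2,3-dimethoxybenzene | CCCCCCCCCCCCCCCCCc1cccc(OC)c1OC | intermediate
10 | 2-(3-heptadecyl-4,5-dimethoxyphenyl)-4,4,5,5-tetramethyl-1,3,2-dioxaborolane | CCCCCCCCCCCCCCCCCc1cc(B2OC(C)(C)C(C)(C)O2)cc(OC)c1OC | intermediate (not isolated)
11 | 3-heptadecyl-4,5-dimethoxyphenol | CCCCCCCCCCCCCCCCCc1cc(O)cc(OC)c1OC | target

**Step count**

Total steps: 6. Longest linear sequence: 5 (steps 1, 2, 3, 5, 6); step 4 is a one-step side branch.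

**Steps most likely to fail**

Step 5. The two primary alkyl fragments may mix statistically at nickel, so that homocoupling and premature reduction of the limiting ester to the alkane outrun cross-coupling. The fallback sets out from 6 and comes back at 9. It gives up the double-decarboxylative pairing and makes the nonyl half a preformed nucleophile. Commercial nonylmagnesium bromide would be transmetalated with ZnCl2 in THF to dinonylzinc F1. Ester 6 would then be coupled with it under nickel catalysis (NiCl2·glyme, 4,4'-di-tert-butyl-2,2'-bipyridine, THF/DMF, rt), a decarboxylative Negishi-type alkyl–alkyl coupling of a redox-active ester. This should give 9 with the same chain bond formed and no statistical dimer of the aryl half.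

Step 6. Borylation of the electron-rich ring may be slow, with borylation next to the C3 methoxy group competing, and the peroxide stage may over-oxidise the electron-rich para-methoxyphenol. The fallback sets out from 2 and comes back at 11. It carries the oxygen position as a chlorine from the start and unveils it without an oxidant. Commercial 5-chloro-2,3-dimethoxybenzaldehyde F3 would be olefinated with ylide 3 made from 2 (NaHMDS, THF) to (Z)-9-(5-chloro-2,3-dimethoxyphenyl)non-8-enoic acid F4. Hydrogenation over sulfided Pt/C, chosen to avoid C–Cl hydrogenolysis, would give 9-(5-chloro-2,3-dimethoxyphenyl)nonanoic acid F5. N-Hydroxyphthalimide and DIC would give 1,3-dioxoisoindolin-2-yl 9-(5-chloro-2,3-dimethoxyphenyl)nonanoate F6. Coupling with 8 under the conditions of step 5 would give 5-chloro-1-heptadecyl-2,3-dimethoxybenzene F7; the electron-rich aryl chloride is not expected to add to nickel at rt. Palladium-catalysed hydroxylation (Pd2(dba)3, tBuXPhos, KOH, dioxane/water, 100 °C) would then convert the C–Cl bond into the phenol 11.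

Step 1. Ylide formation may be incomplete and addition sluggish, because the carboxylate-bearing ylide is poorly soluble and aggregates. The fallback sets out from 1 and comes back at 5. It builds the alkene by metathesis instead. Methylenation of 1 (methyltriphenylphosphonium bromide, KOtBu, THF) would give 1-ethenyl-2,3-dimethoxybenzene F8. Cross-metathesis with commercial non-8-enoic acid (Grubbs second-generation catalyst, CH2Cl2, 40 °C, styrene in excess) would give (E)-9-(2,3-dimethoxyphenyl)non-8-enoic acid F9. Hydrogenation as in step 2 would give 5.

**Further compounds**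

F1 | step 5 | dinonylzinc | CCCCCCCCC[Zn]CCCCCCCCC
F3 | step 6 | 5-chloro-2,3-dimethoxybenzaldehyde (purchased) | COc1cc(Cl)cc(C=O)c1OC
F4 | step 6 | (Z)-9-(5-chloro-2,3-dimethoxyphenyl)non-8-enoic acid | COc1cc(Cl)cc(/C=C\CCCCCCC(=O)O)c1OC
F5 | step 6 | 9-(5-chloro-2,3-dimethoxyphenyl)nonanoic acid | COc1cc(Cl)cc(CCCCCCCCC(=O)O)c1OC
F6 | step 6 | 1,3-dioxoisoindolin-2-yl 9-(5-chloro-2,3-dimethoxyphenyl)nonanoate | COc1cc(Cl)cc(CCCCCCCCC(=O)ON2C(=O)c3ccccc3C2=O)c1OC
F7 | step 6 | 5-chloro-1-heptadecyl-2,3-dimethoxybenzene | CCCCCCCCCCCCCCCCCc1cc(Cl)cc(OC)c1OC
F8 | step 1 | 1-ethenyl-2,3-dimethoxybenzene | COc1cccc(C=C)c1OC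
F9 | step 1 | (E)-9-(2,3-dimethoxyphenyl)non-8-enoic acid | COc1cccc(/C=C/CCCCCCC(=O)O)c1OC
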